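**Retrosynthetic overview**
1. The only ring, the 36-membered lactone, is closed last by an intramolecular Stille coupling (C9–C10); C2=C3 comes from a Wittig reaction of a C35-bound phosphorane and C10=C11 from a Takai olefination.
2. The C21 and C27 ketones and the C11 aldehyde are unmasked together by ozonolysis of two 1,1-disubstituted alkenes and one trisubstituted alkene.
3. The six carbinols (C13, C15, C17, C19, C23, C25) come from one hexaboronate by stereoretentive oxidation.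
4. The hexaboronate is built by Pt-catalysed alkene diboration (C25, C19, C15) alternating with stereospecific boron-to-carbon 1,2-shifts (C23 by a new conjunctive coupling; C17 and C13 by lithiation–borylation).
5. C35 comes from (S)-2-isopropyloxirane; the chain carbons come from 6-bromohex-1-ene, 2-bromopenta-1,4-diene (used twice), but-3-en-1-ol and 4-methylpent-3-en-1-ol.

Assumption: the target is made as the open-chain diketo hexol drawn; locants C1 (lactone carbonyl) to C35 (isopropyl carbinol) are used for all intermediates, whose configurations are fixed by the SMILES; compounds 3 and 32 and both sparteine enantiomers are bought.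
Notation: ligand T is the 3,5-diethylphenyl-TADDOL phenylphosphonite enantiomer that turns 1-alkenes into (R)-1,2-diols after oxidation, and ent-T is its mirror image; the absolute descriptor of ligand T and the MandyPhos enantiomer are to be fixed from precedent or a model substrate.

**Step 1**
Reactants: 1 2,3-dibromoprop-1-ene
Product: 2 2-bromopenta-1,4-diene
Conditions: vinylMgBr, CuI (5 mol%), Et2O/THF, 0 °C → rt
Reagents that add atoms: vinylmagnesium bromide, C=C[Mg]Br
Why: Copper-catalysed allylic substitution by the vinyl Grignard reagent (SN2 and SN2′ give the same product) leaves the vinylic C–Br bond untouched.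

**Step 2**
Reactants: 3 (S)-2-isopropyloxirane; 4 6-bromohex-1-ene
Product: 6 (R)-2-methyldec-9-en-3-ol, via hex-5-en-1-ylmagnesium bromide 5 (not isolated)
Conditions: Mg, THF, rt; then CuI (10 mol%), 3, −30 → 0 °C; aq. NH4Cl
Reagents that add atoms: none
Why: Copper-catalysed Grignard opening of the epoxide at its CH2 carbon (SN2) does not touch the C–O stereocentre, so the (S)-epoxide gives the (R)-carbinol that becomes C35.

**Step 3**
Reactants: 6 (R)-2-methyldec-9-en-3-ol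
Product: 7 (R)-1-methoxy-4-{[(2-methyldec-9-en-3-yl)oxy]methyl}benzene
Conditions: NaH, PMBCl, Bu4NI (cat.), DMF, 0 °C → rt
Reagents that add atoms: 4-methoxybenzyl chloride, COc1ccc(CCl)cc1
Why: Williamson etherification installs a PMB group that survives organolithium, boron and platinum chemistry and is orthogonal to the later silyl ethers.

**Step 4**
Reactants: 7 PMB ether; 2 2-bromopenta-1,4-diene
Product: 9 (R)-1-methoxy-4-{[(2-methyl-11-methylidenetetradec-13-en-3-yl)oxy]methyl}benzene, via alkyl-9-BBN 8 (not isolated)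
Conditions: 9-BBN-H (1.0 equiv), THF, rt; then 2, Pd(dppf)Cl2 (3 mol%), K3PO4 (aq.), DMF, 50 °C
Reagents that add atoms: none
Why: Anti-Markovnikov hydroboration followed by B-alkyl Suzuki–Miyaura coupling with the vinyl bromide gives the C27 exo-methylene (masked ketone) next to the C24=C25 terminal alkene.

**Step 5**
Reactants: 9 skipped diene (C24–C35)
Product: 10 C24,C25-bis(pinacolboronate) of 9
Conditions: B2pin2, Pt(dba)3 (zerovalent platinum, 3 mol%), ligand T (6 mol%), THF, 60 °C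
Reagents that add atoms: bis(pinacolato)diboron, CC1(C)OB(OC1(C)C)B1OC(C)(C)C(C)(C)O1
Why: Enantioselective Pt-catalysed alkene diboration reacts only at the monosubstituted alkene (the 1,1-disubstituted one is inert), and the ligand-controlled face of syn addition sets C25.

**Step 6**
Reactants: 10 C24,C25-bis(pinacolboronate); 2 2-bromopenta-1,4-diene
Product: 12 C23,C25-bis(pinacolboronate) carrying C21 and C27 exo-methylene groups and the C18=C19 alkene, via lithium vinylboronate complex 11 (not isolated)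
Conditions: vinyllithium (1.0 equiv), THF, −78 → 0 °C; then 2, Pd(OAc)2 (3 mol%), MandyPhos ligand C52H50FeN2P2 (3.6 mol%, enantiomer chosen for the C23 configuration shown), NaOTf, THF, 60 °C
Reagents that add atoms: vinyllithium, [Li]C=C
Why: Proposed new method: vinyllithium adds to the less hindered primary boron of the vicinal bis(boronate); the alkenyl-Pd cation formed from 2 (bromide scavenged by NaOTf) binds the vinyl group and triggers an anti 1,2-shift of C24 from boron to C23, and reductive elimination then forms C22–C21 with the ligand-controlled face setting C23; the closest known reaction types are the enantioselective conjunctive cross-coupling of alkyl(vinyl)boronate complexes with alkenyl halides or triflates and the primary-selective homologation of 1,2-bis(boronic esters), neither of which has been shown as a conjunctive coupling on a 1,2-bis(boronate).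

**Step 7**
Reactants: 12 C23,C25-bis(pinacolboronate)
Product: 13 C18,C19,C23,C25-tetrakis(pinacolboronate)
Conditions: B2pin2, Pt(dba)3 (zerovalent platinum, 3 mol%), ligand ent-T (6 mol%), THF, 60 °C
Reagents that add atoms: bis(pinacolato)diboron, CC1(C)OB(OC1(C)C)B1OC(C)(C)C(C)(C)O1
Why: The same Pt-catalysed diboration with the mirror-image ligand sets C19 with the opposite sense (17,19-anti in the target) and again spares both 1,1-disubstituted alkenes.

**Step 8**
Reactants: 14 but-3-en-1-ol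
Product: 15 but-3-en-1-yl 2,4,6-triisopropylbenzoate
Conditions: 2,4,6-triisopropylbenzoic acid, PPh3, DIAD, THF, 0 °C → rt
Reagents that add atoms: 2,4,6-triisopropylbenzoic acid, CC(C)c1cc(C(C)C)c(C(=O)O)c(C(C)C)c1
Why: Mitsunobu esterification gives the hindered benzoate that directs α-lithiation and later serves as the leaving group of the 1,2-shift.

**Step 9**
Reactants: 16 4-methylpent-3-en-1-ol
Product: 17 4-methylpent-3-en-1-yl 2,4,6-triisopropylbenzoate
Conditions: 2,4,6-triisopropylbenzoic acid, PPh3, DIAD, THF, 0 °C → rt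
Reagents that add atoms: 2,4,6-triisopropylbenzoic acid, CC(C)c1cc(C(C)C)c(C(=O)O)c(C(C)C)c1
Why: Mitsunobu esterification gives the second hindered benzoate, whose isopropylidene end is a masked C11 aldehyde.

**Step 10**
Reactants: 13 tetrakis(pinacolboronate); 15 but-3-en-1-yl 2,4,6-triisopropylbenzoate
Product: 20 C17,C19,C23,C25-tetrakis(pinacolboronate) with the C14=C15 alkene, via lithiated benzoate 18 (not isolated), via boronate complex 19 (not isolated)
Conditions: 15, sBuLi, (+)-sparteine, Et2O, −78 °C, 5 h; then 13, −78 → 40 °C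
Reagents that add atoms: none
Why: Lithiation–borylation (primary-selective homologation of a 1,2-bis(boronic ester)): the (+)-sparteine-controlled (R)-carbenoid adds with retention to the primary C18 boron, and a stereospecific 1,2-metallate shift with inversion expels the benzoate, forming C17–C18 and setting C17.

**Step 11**
Reactants: 20 tetrakis(pinacolboronate) with C14=C15 alkene
Product: 21 C14,C15,C17,C19,C23,C25-hexakis(pinacolboronate)
Conditions: B2pin2, Pt(dba)3 (zerovalent platinum, 3 mol%), ligand T (6 mol%), THF, 60 °C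
Reagents that add atoms: bis(pinacolato)diboron, CC1(C)OB(OC1(C)C)B1OC(C)(C)C(C)(C)O1
Why: Pt-catalysed enantioselective diboration of the only monosubstituted alkene sets C15 under ligand control.

**Step 12**
Reactants: 21 hexakis(pinacolboronate); 17 4-methylpent-3-en-1-yl 2,4,6-triisopropylbenzoate
Product: 24 C13,C15,C17,C19,C23,C25-hexakis(pinacolboronate) with the C11 isopropylidene terminus, via lithiated homoprenyl benzoate 22 (not isolated), via boronate complex 23 (not isolated)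
Conditions: 17, sBuLi, (+)-sparteine, Et2O, −78 °C, 5 h; then 21, −78 → 40 °C
Reagents that add atoms: none
Why: A second lithiation–borylation at the primary C14 boron (retentive borylation of the (R)-carbenoid, invertive 1,2-metallate shift) forms C13–C14 and sets C13, and the trisubstituted alkene it brings marks C11 for ozonolysis.

**Step 13**
Reactants: 24 hexakis(pinacolboronate)
Product: 25 C13,C15,C17,C19,C23,C25-hexol (C35 PMB ether; C21 and C27 exo-methylene; C11 isopropylidene)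
Conditions: H2O2 (30%), NaOH (3 M), THF, 0 °C → rt
Reagents that add atoms: hydrogen peroxide, OO
Why: Alkaline peroxide oxidation converts each C–B bond into C–O by a stereoretentive boron-to-oxygen 1,2-shift, so all six carbinol configurations follow from the boronates.

**Step 14**
Reactants: 25 hexol
Product: 26 hexakis(triethylsilyl) ether of 25
Conditions: TESOTf, 2,6-lutidine, CH2Cl2, −78 → 0 °C
Reagents that add atoms: triethylsilyl trifluoromethanesulfonate, CC[Si](CC)(CC)OS(=O)(=O)C(F)(F)F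
Why: Silylation of all six secondary alcohols gives ethers that can be removed at the end with buffered fluoride instead of acid.

**Step 15**
Reactants: 26 hexakis(triethylsilyl) ether
Product: 27 C35 alcohol
Conditions: DDQ, CH2Cl2/pH 7 buffer (10:1), 0 °C
Reagents that add atoms: none
Why: Oxidative PMB cleavage by DDQ frees only the C35 hydroxyl and is done before the ozonolysis and before any polyene is present.

**Step 16**
Reactants: 27 C35 alcohol
Product: 28 C11 aldehyde C21,C27-diketone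
Conditions: O3, CH2Cl2, −78 °C; then PPh3, −78 °C → rt
Reagents that add atoms: ozone, [O-][O+]=O
Why: Ozonolysis with reductive work-up cleaves the two 1,1-disubstituted alkenes to the C21 and C27 ketones and the trisubstituted alkene to the C11 aldehyde (acetone is lost); no other alkene is present.

**Step 17**
Reactants: 28 aldehyde diketone
Product: 29 (E)-C10 vinyl iodide
Conditions: CrCl2 (divalent chromium), CHI3, THF/1,4-dioxane (1:6), 0 °C → rt, dark
Reagents that add atoms: iodoform, IC(I)I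
Why: Takai olefination with the geminal dichromium reagent is selective for the aldehyde over the two ketones and gives the (E)-vinyl iodide, adding C10.

**Step 18**
Reactants: 29 vinyl iodide alcohol; 30 2-bromopropanoyl bromide
Product: 31 C35 2-bromopropanoate (both epimers at the bromine-bearing carbon)
Conditions: pyridine, CH2Cl2, 0 °C
Reagents that add atoms: none
Why: The acyl bromide esterifies the hindered C35 alcohol under mild conditions; the uncontrolled bromo-substituted centre later becomes the sp2 carbon C2.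

**Step 19**
Reactants: 32 (E)-pent-2-en-4-yn-1-ol
Product: 33 (2E,4E)-5-(tributylstannyl)penta-2,4-dien-1-ol
Conditions: Bu3SnH, PdCl2(PPh3)2 (2 mol%), THF, 0 °C
Reagents that add atoms: tributyltin hydride, CCCC[SnH](CCCC)CCCC
Why: Palladium-catalysed syn hydrostannation of the terminal alkyne places tin on the terminal carbon and gives the (E)-alkenylstannane.

**Step 20**
Reactants: 33 stannyl dienol
Product: 35 (2E,4E,6E)-7-(tributylstannyl)hepta-2,4,6-trienal, via stannyl dienal 34 (not isolated)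
Conditions: MnO2, Ph3P=CHCHO (1.1 equiv), CH2Cl2, rt → 40 °C
Reagents that add atoms: (triphenylphosphoranylidene)acetaldehyde, O=CC=P(c1ccccc1)(c1ccccc1)c1ccccc1
Why: Tandem allylic oxidation and Wittig two-carbon homologation with a stabilised ylide gives the new (E)-alkene (C4=C5 of the target).

**Step 21**
Reactants: 31 C35 2-bromopropanoate; 35 stannyl trienal
Product: 38 C35 (2E,4E,6E,8E)-2-methyl-9-(tributylstannyl)nona-2,4,6,8-tetraenoate bearing the C10 vinyl iodide, via phosphonium bromide 36 (not isolated), via phosphorane 37 (not isolated)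
Conditions: PPh3, MeCN, 60 °C; aq. K2CO3/CH2Cl2, 0 °C; then 35, CH2Cl2, rt → 40 °C, dark
Reagents that add atoms: none
Why: SN2 displacement of bromide by PPh3 and deprotonation give an ester-stabilised ylide, and its Wittig olefination with the enal forms the (E)-trisubstituted C2=C3 bond while leaving both ketones untouched.

**Step 22**
Reactants: 38 seco stannane iodide
Product: 39 hexakis(triethylsilyl) macrolide
Conditions: Pd2(dba)3 (zerovalent palladium, 20 mol%), AsPh3, iPr2NEt, DMF/THF, 1 mM, rt, dark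
Reagents that add atoms: none
Why: Intramolecular Stille coupling under high dilution forms C9–C10 with retention of both alkene geometries and closes the 36-membered ring as the all-E pentaene.

**Step 23**
Reactants: 39 hexakis(triethylsilyl) macrolide
Product: 40 CNP0167014.1
Conditions: HF·pyridine, excess pyridine, THF, 0 °C → rt, dark; aq. NaHCO3
Reagents that add atoms: none
Why: Buffered fluoride desilylation removes the six TES ethers without acid-promoted ketalisation or dehydration of the β-hydroxy ketones and does not touch any stereocentre.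

**Compound list**
1 | 2,3-dibromoprop-1-ene | BrCC(Br)=C | starting material
2 | 2-bromopenta-1,4-diene | C=CCC(Br)=C | intermediate
3 | (S)-2-isopropyloxirane | CC(C)[C@H]1CO1 | starting material
4 | 6-bromohex-1-ene | BrCCCCC=C | starting material
5 | hex-5-en-1-ylmagnesium bromide | C=CCCCC[Mg]Br | intermediate
6 | (R)-2-methyldec-9-en-3-ol | CC(C)[C@H](O)CCCCCC=C | intermediate
7 | (R)-1-methoxy-4-{[(2-methyldec-9-en-3-yl)oxy]methyl}benzene | CC(C)[C@H](OCc1ccc(OC)cc1)CCCCCC=C | intermediate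
8 | 9-[(8R)-8-(4-methoxybenzyloxy)-9-methyldecyl]-9-borabicyclo[3.3.1]nonane | CC(C)[C@H](OCc1ccc(OC)cc1)CCCCCCCB1C2CCCC1CCC2 | intermediate
9 | (R)-1-methoxy-4-{[(2-methyl-11-methylidenetetradec-13-en-3-yl)oxy]methyl}benzene (C24–C35; C27 exo-methylene) | CC(C)[C@H](OCc1ccc(OC)cc1)CCCCCCCC(=C)CC=C | intermediate
10 | 9 with Bpin on C25 and C24 | CC(C)[C@H](OCc1ccc(OC)cc1)CCCCCCCC(=C)C[C@@H](B1OC(C)(C)C(C)(C)O1)CB1OC(C)(C)C(C)(C)O1 | intermediate
11 | lithium vinylboronate complex of 10 at the C24 boron | CC(C)[C@H](OCc1ccc(OC)cc1)CCCCCCCC(=C)C[C@@H](B1OC(C)(C)C(C)(C)O1)C[B-]1(C=C)OC(C)(C)C(C)(C)O1.[Li+] | intermediate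
12 | C18–C35 chain with Bpin on C25 and C23, exo-methylene on C27 and C21, alkene C18=C19 | CC(C)[C@H](OCc1ccc(OC)cc1)CCCCCCCC(=C)C[C@@H](B1OC(C)(C)C(C)(C)O1)C[C@H](B1OC(C)(C)C(C)(C)O1)CC(=C)CC=C | intermediate
13 | 12 with Bpin added on C19 and C18 | CC(C)[C@H](OCc1ccc(OC)cc1)CCCCCCCC(=C)C[C@@H](B1OC(C)(C)C(C)(C)O1)C[C@H](B1OC(C)(C)C(C)(C)O1)CC(=C)C[C@H](B1OC(C)(C)C(C)(C)O1)CB1OC(C)(C)C(C)(C)O1 | intermediate
14 | but-3-en-1-ol | OCCC=C | starting material
15 | but-3-en-1-yl 2,4,6-triisopropylbenzoate | C=CCCOC(=O)c1c(C(C)C)cc(C(C)C)cc1C(C)C | intermediate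
16 | 4-methylpent-3-en-1-ol | OCCC=C(C)C | starting material
17 | 4-methylpent-3-en-1-yl 2,4,6-triisopropylbenzoate | CC(C)=CCCOC(=O)c1c(C(C)C)cc(C(C)C)cc1C(C)C | intermediate
18 | (R)-1-lithiobut-3-en-1-yl 2,4,6-triisopropylbenzoate ((+)-sparteine complex) | [Li][C@H](CC=C)OC(=O)c1c(C(C)C)cc(C(C)C)cc1C(C)C | intermediate
19 | lithium boronate complex of 13 and 18 at the C18 boron | CC(C)[C@H](OCc1ccc(OC)cc1)CCCCCCCC(=C)C[C@@H](B1OC(C)(C)C(C)(C)O1)C[C@H](B1OC(C)(C)C(C)(C)O1)CC(=C)C[C@H](B1OC(C)(C)C(C)(C)O1)C[B-]1([C@H](CC=C)OC(=O)c2c(C(C)C)cc(C(C)C)cc2C(C)C)OC(C)(C)C(C)(C)O1.[Li+] | intermediate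
20 | C14–C35 chain with Bpin on C25, C23, C19 and C17, alkene C14=C15 | CC(C)[C@H](OCc1ccc(OC)cc1)CCCCCCCC(=C)C[C@@H](B1OC(C)(C)C(C)(C)O1)C[C@H](B1OC(C)(C)C(C)(C)O1)CC(=C)C[C@H](B1OC(C)(C)C(C)(C)O1)C[C@@H](B1OC(C)(C)C(C)(C)O1)CC=C | intermediate
21 | 20 with Bpin added on C15 and C14 | CC(C)[C@H](OCc1ccc(OC)cc1)CCCCCCCC(=C)C[C@@H](B1OC(C)(C)C(C)(C)O1)C[C@H](B1OC(C)(C)C(C)(C)O1)CC(=C)C[C@H](B1OC(C)(C)C(C)(C)O1)C[C@@H](B1OC(C)(C)C(C)(C)O1)C[C@@H](B1OC(C)(C)C(C)(C)O1)CB1OC(C)(C)C(C)(C)O1 | intermediate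
22 | (R)-1-lithio-4-methylpent-3-en-1-yl 2,4,6-triisopropylbenzoate ((+)-sparteine complex) | [Li][C@H](CC=C(C)C)OC(=O)c1c(C(C)C)cc(C(C)C)cc1C(C)C | intermediate
23 | lithium boronate complex of 21 and 22 at the C14 boron | CC(C)[C@H](OCc1ccc(OC)cc1)CCCCCCCC(=C)C[C@@H](B1OC(C)(C)C(C)(C)O1)C[C@H](B1OC(C)(C)C(C)(C)O1)CC(=C)C[C@H](B1OC(C)(C)C(C)(C)O1)C[C@@H](B1OC(C)(C)C(C)(C)O1)C[C@@H](B1OC(C)(C)C(C)(C)O1)C[B-]1([C@H](CC=C(C)C)OC(=O)c2c(C(C)C)cc(C(C)C)cc2C(C)C)OC(C)(C)C(C)(C)O1.[Li+] | intermediate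
24 | C11–C35 chain with Bpin on C25, C23, C19, C17, C15 and C13 and an isopropylidene group on C11 | CC(C)[C@H](OCc1ccc(OC)cc1)CCCCCCCC(=C)C[C@@H](B1OC(C)(C)C(C)(C)O1)C[C@H](B1OC(C)(C)C(C)(C)O1)CC(=C)C[C@H](B1OC(C)(C)C(C)(C)O1)C[C@@H](B1OC(C)(C)C(C)(C)O1)C[C@@H](B1OC(C)(C)C(C)(C)O1)C[C@@H](B1OC(C)(C)C(C)(C)O1)CC=C(C)C | intermediate
25 | C13,C15,C17,C19,C23,C25-hexol (C35 PMB ether; C21 and C27 exo-methylene; C11 isopropylidene) | CC(C)[C@H](OCc1ccc(OC)cc1)CCCCCCCC(=C)C[C@@H](O)C[C@H](O)CC(=C)C[C@H](O)C[C@@H](O)C[C@@H](O)C[C@@H](O)CC=C(C)C | intermediate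
26 | hexakis(triethylsilyl) ether of 25 | CC(C)[C@H](OCc1ccc(OC)cc1)CCCCCCCC(=C)C[C@@H](O[Si](CC)(CC)CC)C[C@H](O[Si](CC)(CC)CC)CC(=C)C[C@H](O[Si](CC)(CC)CC)C[C@@H](O[Si](CC)(CC)CC)C[C@@H](O[Si](CC)(CC)CC)C[C@@H](O[Si](CC)(CC)CC)CC=C(C)C | intermediate
27 | C35 alcohol (26 without PMB) | CC(C)[C@H](O)CCCCCCCC(=C)C[C@@H](O[Si](CC)(CC)CC)C[C@H](O[Si](CC)(CC)CC)CC(=C)C[C@H](O[Si](CC)(CC)CC)C[C@@H](O[Si](CC)(CC)CC)C[C@@H](O[Si](CC)(CC)CC)C[C@@H](O[Si](CC)(CC)CC)CC=C(C)C | intermediate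
28 | C11 aldehyde, C21 and C27 ketones, C35 alcohol, six TES ethers | CC(C)[C@H](O)CCCCCCCC(=O)C[C@@H](O[Si](CC)(CC)CC)C[C@H](O[Si](CC)(CC)CC)CC(=O)C[C@H](O[Si](CC)(CC)CC)C[C@@H](O[Si](CC)(CC)CC)C[C@@H](O[Si](CC)(CC)CC)C[C@@H](O[Si](CC)(CC)CC)CC=O | intermediate
29 | (E)-C10 vinyl iodide, C21 and C27 ketones, C35 alcohol, six TES ethers | CC(C)[C@H](O)CCCCCCCC(=O)C[C@@H](O[Si](CC)(CC)CC)C[C@H](O[Si](CC)(CC)CC)CC(=O)C[C@H](O[Si](CC)(CC)CC)C[C@@H](O[Si](CC)(CC)CC)C[C@@H](O[Si](CC)(CC)CC)C[C@@H](O[Si](CC)(CC)CC)C/C=C/I | intermediate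
30 | 2-bromopropanoyl bromide | CC(Br)C(=O)Br | starting material
31 | C35 2-bromopropanoate of 29 | CC(C)[C@H](OC(=O)C(C)Br)CCCCCCCC(=O)C[C@@H](O[Si](CC)(CC)CC)C[C@H](O[Si](CC)(CC)CC)CC(=O)C[C@H](O[Si](CC)(CC)CC)C[C@@H](O[Si](CC)(CC)CC)C[C@@H](O[Si](CC)(CC)CC)C[C@@H](O[Si](CC)(CC)CC)C/C=C/I | intermediate
32 | (E)-pent-2-en-4-yn-1-ol | OC/C=C/C#C | starting material
33 | (2E,4E)-5-(tributylstannyl)penta-2,4-dien-1-ol | OC/C=C/C=C/[Sn](CCCC)(CCCC)CCCC | intermediate
34 | (2E,4E)-5-(tributylstannyl)penta-2,4-dienal | O=C/C=C/C=C/[Sn](CCCC)(CCCC)CCCC | intermediate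
35 | (2E,4E,6E)-7-(tributylstannyl)hepta-2,4,6-trienal | O=C/C=C/C=C/C=C/[Sn](CCCC)(CCCC)CCCC | intermediate
36 | triphenylphosphonium bromide from 31 | CC(C)[C@H](OC(=O)C(C)[P+](c1ccccc1)(c1ccccc1)c1ccccc1)CCCCCCCC(=O)C[C@@H](O[Si](CC)(CC)CC)C[C@H](O[Si](CC)(CC)CC)CC(=O)C[C@H](O[Si](CC)(CC)CC)C[C@@H](O[Si](CC)(CC)CC)C[C@@H](O[Si](CC)(CC)CC)C[C@@H](O[Si](CC)(CC)CC)C/C=C/I.[Br-] | intermediate
37 | C35 2-(triphenylphosphoranylidene)propanoate | CC(C)[C@H](OC(=O)C(C)=P(c1ccccc1)(c1ccccc1)c1ccccc1)CCCCCCCC(=O)C[C@@H](O[Si](CC)(CC)CC)C[C@H](O[Si](CC)(CC)CC)CC(=O)C[C@H](O[Si](CC)(CC)CC)C[C@@H](O[Si](CC)(CC)CC)C[C@@H](O[Si](CC)(CC)CC)C[C@@H](O[Si](CC)(CC)CC)C/C=C/I | intermediate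
38 | C35 (2E,4E,6E,8E)-2-methyl-9-(tributylstannyl)nona-2,4,6,8-tetraenoate with (E)-C10 vinyl iodide | CC(C)[C@H](OC(=O)/C(C)=C/C=C/C=C/C=C/[Sn](CCCC)(CCCC)CCCC)CCCCCCCC(=O)C[C@@H](O[Si](CC)(CC)CC)C[C@H](O[Si](CC)(CC)CC)CC(=O)C[C@H](O[Si](CC)(CC)CC)C[C@@H](O[Si](CC)(CC)CC)C[C@@H](O[Si](CC)(CC)CC)C[C@@H](O[Si](CC)(CC)CC)C/C=C/I | intermediate
39 | 13,15,17,19,23,25-hexakis-O-(triethylsilyl) macrolide | CC(C)[C@H]1CCCCCCCC(=O)C[C@@H](O[Si](CC)(CC)CC)C[C@H](O[Si](CC)(CC)CC)CC(=O)C[C@H](O[Si](CC)(CC)CC)C[C@@H](O[Si](CC)(CC)CC)C[C@@H](O[Si](CC)(CC)CC)C[C@@H](O[Si](CC)(CC)CC)C/C=C/C=C/C=C/C=C/C=C(\C)/C(=O)O1 | intermediate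
40 | CNP0167014.1 (2E,4E,6E,8E,10E; 13S,15S,17S,19R,23S,25S,35R) | CC(C)[C@H]1CCCCCCCC(=O)C[C@@H](O)C[C@H](O)CC(=O)C[C@H](O)C[C@@H](O)C[C@@H](O)C[C@@H](O)C/C=C/C=C/C=C/C=C/C=C(\C)/C(=O)O1 | target

**Step count.** Total: 23 steps. Longest linear sequence: 18 steps (steps 2–7, 10–18, 21–23).

**Steps most likely to fail and fallbacks**

Step 6 (new conjunctive coupling; risks are poor primary/secondary selectivity in the vinyl addition and mismatched stereocontrol at C23). The fallback uses the known lithiation–borylation homologation; it sets out from 10 and comes back at 12. Bromide 2 is treated with tBuLi to give penta-1,4-dien-2-yllithium F1, which opens oxirane (BF3·OEt2) to give 3-methylidenehex-5-en-1-ol F2. Mitsunobu esterification gives 3-methylidenehex-5-en-1-yl 2,4,6-triisopropylbenzoate F3. Treatment with sBuLi and (−)-sparteine gives the (S)-lithiated benzoate F4, which adds to the primary boron of 10 to give boronate complex F5; warming triggers the 1,2-shift and returns 12.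

Step 17 (Takai olefination; risks are E/Z erosion and sluggish reaction next to the silyloxy group). The fallback sets out from 28 and comes back at 29. Seyferth–Gilbert homologation of the aldehyde with the Ohira–Bestmann reagent (K2CO3, MeOH, 0 °C) gives terminal alkyne F6. Hydrostannation (Bu3SnH, PdCl2(PPh3)2) gives (E)-vinylstannane F7, and iododestannylation with I2 then gives 29 with retention of geometry.

Step 22 (36-membered Stille ring closure). The fallback closes the ring at C2=C3 instead; it sets out from 29 and comes back at 39. Intermolecular Stille coupling of 29 with 35 gives open-chain tetraenal alcohol F8. Acylation with 30 gives bromo ester F9, and PPh3 gives phosphonium bromide F10. Aqueous K2CO3 gives phosphorane F11, which undergoes an intramolecular Wittig olefination under high dilution to give 39.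

**Further compounds**
F1 | step 6 | penta-1,4-dien-2-yllithium | [Li]C(=C)CC=C
F2 | step 6 | 3-methylidenehex-5-en-1-ol | OCCC(=C)CC=C
F3 | step 6 | 3-methylidenehex-5-en-1-yl 2,4,6-triisopropylbenzoate | C=CCC(=C)CCOC(=O)c1c(C(C)C)cc(C(C)C)cc1C(C)C
F4 | step 6 | (S)-1-lithio-3-methylidenehex-5-en-1-yl 2,4,6-triisopropylbenzoate | [Li][C@@H](CC(=C)CC=C)OC(=O)c1c(C(C)C)cc(C(C)C)cc1C(C)C
F5 | step 6 | lithium boronate complex of 10 and F4 at the C24 boron | CC(C)[C@H](OCc1ccc(OC)cc1)CCCCCCCC(=C)C[C@@H](B1OC(C)(C)C(C)(C)O1)C[B-]1([C@@H](CC(=C)CC=C)OC(=O)c2c(C(C)C)cc(C(C)C)cc2C(C)C)OC(C)(C)C(C)(C)O1.[Li+]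
F6 | step 17 | C10–C11 terminal alkyne analogue of 29 | CC(C)[C@H](O)CCCCCCCC(=O)C[C@@H](O[Si](CC)(CC)CC)C[C@H](O[Si](CC)(CC)CC)CC(=O)C[C@H](O[Si](CC)(CC)CC)C[C@@H](O[Si](CC)(CC)CC)C[C@@H](O[Si](CC)(CC)CC)C[C@@H](O[Si](CC)(CC)CC)CC#C
F7 | step 17 | (E)-C10 vinylstannane analogue of 29 | CC(C)[C@H](O)CCCCCCCC(=O)C[C@@H](O[Si](CC)(CC)CC)C[C@H](O[Si](CC)(CC)CC)CC(=O)C[C@H](O[Si](CC)(CC)CC)C[C@@H](O[Si](CC)(CC)CC)C[C@@H](O[Si](CC)(CC)CC)C[C@@H](O[Si](CC)(CC)CC)C/C=C/[Sn](CCCC)(CCCC)CCCC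
F8 | step 22 | open-chain (4E,6E,8E,10E)-tetraenal with free C35 alcohol | CC(C)[C@H](O)CCCCCCCC(=O)C[C@@H](O[Si](CC)(CC)CC)C[C@H](O[Si](CC)(CC)CC)CC(=O)C[C@H](O[Si](CC)(CC)CC)C[C@@H](O[Si](CC)(CC)CC)C[C@@H](O[Si](CC)(CC)CC)C[C@@H](O[Si](CC)(CC)CC)C/C=C/C=C/C=C/C=C/C=O
F9 | step 22 | C35 2-bromopropanoate of F8 | CC(C)[C@H](OC(=O)C(C)Br)CCCCCCCC(=O)C[C@@H](O[Si](CC)(CC)CC)C[C@H](O[Si](CC)(CC)CC)CC(=O)C[C@H](O[Si](CC)(CC)CC)C[C@@H](O[Si](CC)(CC)CC)C[C@@H](O[Si](CC)(CC)CC)C[C@@H](O[Si](CC)(CC)CC)C/C=C/C=C/C=C/C=C/C=O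
F10 | step 22 | triphenylphosphonium bromide from F9 | CC(C)[C@H](OC(=O)C(C)[P+](c1ccccc1)(c1ccccc1)c1ccccc1)CCCCCCCC(=O)C[C@@H](O[Si](CC)(CC)CC)C[C@H](O[Si](CC)(CC)CC)CC(=O)C[C@H](O[Si](CC)(CC)CC)C[C@@H](O[Si](CC)(CC)CC)C[C@@H](O[Si](CC)(CC)CC)C[C@@H](O[Si](CC)(CC)CC)C/C=C/C=C/C=C/C=C/C=O.[Br-]
F11 | step 22 | phosphorane from F10 | CC(C)[C@H](OC(=O)C(C)=P(c1ccccc1)(c1ccccc1)c1ccccc1)CCCCCCCC(=O)C[C@@H](O[Si](CC)(CC)CC)C[C@H](O[Si](CC)(CC)CC)CC(=O)C[C@H](O[Si](CC)(CC)CC)C[C@@H](O[Si](CC)(CC)CC)C[C@@H](O[Si](CC)(CC)CC)C[C@@H](O[Si](CC)(CC)CC)C/C=C/C=C/C=C/C=C/C=O
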